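In a one-step world every partner makes one product. The partner charge is smaller than the two substrates together, which makes it the limiting reagent, and this flask would stop at a conversion of 30.0%.

- Saturday's: left-handed substrate 0.80 M; right-handed substrate 0.80 M; partner 0.48 M; protic impurity 0.040 M; catalyst 0.40 mM; the very flask that is asked about, followed so far
- flask: left-handed substrate 0.80 M; partner 0.480 M; protic impurity 0.0400 M; catalyst 0.40 mM; right-handed substrate 0.80 M; time 1.0 h

Saturday's run (percent of the left-handed substrate and right-handed substrate together charged)

| time / min | left-handed substrate / % | right-handed substrate / % |
|---|---|---|
| 1.00 | 44.2 | 49.1 |
| 1.33 | 45.2 | 47.6 |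
| 2.00 | 42.9 | 48.6 |
| 3.00 | 41.6 | 47.0 |
| 5.00 | 38.4 | 46.9 |
| 8.00 | 36.4 | 45.9 |
| 12.0 | 36.6 | 46.6 |

(standard deviation of a reading: 1 percentage point)

- catalyst is single-handed; left-handed substrate and right-handed substrate are mirror images of each other, charged as a racemate, each of them at the stated concentration
- an excess is the difference of the two amounts in percent of their sum
- an excess is below zero if the other one leads

- part of the left-handed substrate and right-handed substrate charged together that has reacted at 1.0 h
- excess of left-handed product over right-handed product in the product at 1.0 h
- excess of right-handed substrate over left-handed substrate among what is left of the two at 1.0 h

In Saturday's run, which follows this very flask, the last two readings average a conversion of 17.2%, lower than that ceiling. Dividing this by the ceiling gives the quantity I carry, 57.5%, the product share of the partner, that is, product made per partner charged. The protic impurity amounts to 8.33% of the partner, less than the 42.5% that goes missing, so I suppose that the partner also decays by itself.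

I assume a pseudo-first-order loss of partner, split in fixed proportion between product and the other routes. Integrating that rate gives the conversion as the stopping value times one minus exp(−t/τ), and the reading at 3.00 min gives a time constant τ of 2.77 min. That is the first rung of the ladder. The next is the last reading at 12.0 min, which lies 4.33 time constants out, and the readings are flat by then. The last rung is the asked 1.0 h, far longer than τ, so my own figure for the conversion stays at 17.2%.

The forecast gives 17.7%, 56% and 12%, and says the stall “looks like the catalyst dying”; there I differ from it.

The flask gives 19.6%, 46.5% and 11.3%, so the forecast's product excess stands 9.5 percentage points too high and its other two values lie within tolerance. At 1.00 h this flask holds 0% of its partner and 100% of its catalyst. Reckoned on the flask's conversion, the product share is 65.3%, where the scattered readings gave me 57.5%.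

    partner + protic impurity → quenched reagent (k = 0.670 M⁻¹ min⁻¹)
    partner → decomposed reagent (k = 0.0970 min⁻¹)
    partner + catalyst + left-handed substrate → catalyst + left-handed product (k = 580 M⁻² min⁻¹)
    partner + catalyst + right-handed substrate → catalyst + right-handed product (k = 190 M⁻² min⁻¹)

In the same flask charged with 0.12 M of partner, the share 57.5% gives a conversion of 4.31%. The computed flask reaches 4.98%.

The data come from a simulation on assumed constants, noise included.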